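At 25 min of stirring I had to say what stood in a flask charged like the winter run, but with twice the coupling partner.

- winter: solid substrate 16 mM; coupling partner 6.4 mM; protic impurity 0.80 mM; run made earlier
- flask: solid substrate 16 mM; coupling partner 12.8 mM; protic impurity 0.800 mM; time 25 min

- winter (time / min: product / %, solid substrate / %): 0.667: 0.3, 99.9; 1.00: 0.3, 99.3; 1.50: 0.1, 98.7; 2.50: 0.8, 98.3; 5.00: 2.5, 97.1; 8.00: 4.6, 94.6

(each reading ± 0.5 percentage points)

- solid, in amounts per volume of the solution: solid substrate
- at the start none of the solid substrate is in solution
- what has only dissolved of solid substrate counts as not reacted
- the reaction counts as stopped when no species that holds the solid substrate changes by six tenths of a point or more over the second half of the time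

- the state of affairs at 25 min: stopped, and by what, or still going (for what has run out or reacted, a solid counts together with what of it has only dissolved) (it is still moving / the coupling partner has run out first / all of the solid substrate has reacted)
- the product standing at 25 min, as a percentage of the solid substrate charged

I worked with the fraction of solid substrate left. At the last winter reading it was 94.6%, and the loss over 8.00 min came to 0.108 mM/min: this is the supply, the amount per volume leaving the solid each minute. Already by 2.50 min the winter solid's average loss stood at 0.109 mM/min, about the same as the supply, while product stood at 0.8%, about half of the points the solid had lost. So I carried the supply unchanged into the new flask and took dissolving for the rate-limiting step, though the winter run, with its one charge of partner, does not show it.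

The product readings gave a second way. From 2.50 min to 8.00 min they rose at 0.111 mM/min. Run forward to 25 min, the solid way gave 16.9% and the product way 16.3%, which lay 0.60 percentage points apart. The solid way counted as reacted what had merely dissolved, and the winter balance, as read, lacked 0.8 points at its last reading, so I took the solid way for the one that cheated. I committed to the product way. The supply reckoned over 25 min came to 2.70 mM, less than the 12.0 mM of partner that remained once the impurity's own amount was taken off, and less than the 16 mM of solid substrate charged, so I expected the flask still to be moving.

The forecast said 21%, between 15% and 31%, and it is still moving, reasoning that “The early solid loss looks gradual, so dissolution is at least partly limiting”. Its centre stood above my figure.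

The flask gave 17.5%, and it is still moving. Taken without scatter at the time of the last winter reading, raising the partner to this flask's charge and changing nothing else moved product from 4.86% to 5.36%.

    solid substrate ⇌ dissolved substrate, rate k1*(cs1 - [dissolved substrate]) while solid is left; crystals form when [dissolved substrate] > cs1 (solubility = 7.70 mM, k = 0.0150 /min)
    dissolved substrate + coupling partner → product (k = 173 /M/min)
    coupling partner + protic impurity → quenched reagent (k = 694 /M/min)

The supply reckoned over 25 min was 16.9% of this flask's charge, against 17.9% for product and dissolved substrate together. On the neighbour flask charged with 6.4 mM of solid substrate, the same supply came to 42.2% of its charge, and that neighbour stood at 43.6% product with 1.11% dissolved.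

(Readings and results were generated by integration from invented constants, noise included.)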